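**Assumption:** Gancaonin J has no stereocentre and no stereogenic double bond, so the SMILES defines one achiral compound and no stereocontrol is needed.

## Retrosynthetic overview

- Both prenyl groups are made last, by double cross-metathesis of a 3',5'-diallyl dihydrochalcone with 2-methyl-2-butene, so no direct C-prenylation is used.
- The 3',5'-diallyl-2',4'-diol comes from one double aromatic Claisen rearrangement of the 2',4'-bis(allyl) ether. The allyl ethers are the latent C-substituents and also the only thing that distinguishes the ring A phenols from the ring B phenol.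
- The saturated three-carbon bridge comes from rhodium-catalysed 1,4-addition of unprotected 4-hydroxyphenylboronic acid to an aryl vinyl ketone (Cβ–aryl bond). This replaces the usual Claisen–Schmidt condensation and enone reduction, which would clash with the alkenes.
- The aryl vinyl ketone comes from α-methylenation of 2',4'-bis(allyloxy)acetophenone, itself from 2',4'-dihydroxyacetophenone and allyl bromide.
- No ring is formed: ring A is bought as resacetophenone and ring B as the boronic acid.

## Route

**Step 1**
Reactants: 1 1-(2,4-dihydroxyphenyl)ethan-1-one; 2 allyl bromide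
Product: 4 1-[2,4-bis(allyloxy)phenyl]ethan-1-one, via mono-allyl ether 3 (not isolated)
Conditions: allyl bromide (2.5 equiv), K2CO3 (3 equiv), DMF, 60 °C, 12 h
Reagents that add atoms: allyl bromide, C=CCBr
Why: Williamson ether synthesis, in which the free 4'-OH is alkylated first and the chelated 2'-OH follows in warm DMF with excess bromide and K2CO3.

**Step 2**
Reactants: 4 1-[2,4-bis(allyloxy)phenyl]ethan-1-one; 5 paraformaldehyde
Product: 7 1-[2,4-bis(allyloxy)phenyl]prop-2-en-1-one, via Mannich base 6 (not isolated)
Conditions: (CH2O)n (2.5 equiv), iPr2NH2+ CF3CO2− (1 equiv), CF3CO2H (10 mol %), THF, reflux, 6 h; product kept cold over a trace of BHT and used at once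
Reagents that add atoms: paraformaldehyde (formaldehyde unit), C=O
Why: Mannich condensation followed by β-elimination (direct α-methylenation of a methyl ketone), in which the enol adds to the iminium ion from formaldehyde and diisopropylamine and the hindered amine is expelled from the Mannich base under the reaction conditions, while the allyl aryl ethers are inert to the weakly acidic buffer.

**Step 3**
Reactants: 7 1-[2,4-bis(allyloxy)phenyl]prop-2-en-1-one; 8 4-hydroxyphenylboronic acid
Product: 9 1-[2,4-bis(allyloxy)phenyl]-3-(4-hydroxyphenyl)propan-1-one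
Conditions: 8 (1.5 equiv), [Rh(OH)(cod)]2 (2 mol %), dioxane/H2O 10:1, 25–40 °C, argon
Reagents that add atoms: 4-hydroxyphenylboronic acid, OB(O)c1ccc(O)cc1
Why: Hayashi–Miyaura rhodium-catalysed 1,4-addition, in which the aryl group passes from boron to rhodium, adds across the electron-poor vinyl ketone much faster than across the unactivated allyl ether alkenes and is released by protonolysis with water, so the saturated ketone is formed directly and the free phenol is tolerated under base-free conditions.

**Step 4**
Reactants: 9 1-[2,4-bis(allyloxy)phenyl]-3-(4-hydroxyphenyl)propan-1-one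
Product: 11 1-(3,5-diallyl-2,4-dihydroxyphenyl)-3-(4-hydroxyphenyl)propan-1-one, via mono-rearranged phenol 10 (not isolated)
Conditions: PhNEt2, 200 °C, sealed tube, argon, 6–8 h
Reagents that add atoms: none
Why: Double aromatic Claisen rearrangement ([3,3]-sigmatropic shift then rearomatisation, twice), in which the 2'-O-allyl group can only reach C3' and the 4'-O-allyl group is then left with C5', so whichever ether moves first the open ortho and para positions funnel both allyl groups to C3' and C5', while ring B carries no allyl ether and is untouched and the basic solvent suppresses acid-catalysed cyclisation of the o-allylphenols.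

**Step 5**
Reactants: 11 1-(3,5-diallyl-2,4-dihydroxyphenyl)-3-(4-hydroxyphenyl)propan-1-one; 12 2-methyl-2-butene
Product: 14 Gancaonin J 1-[2,4-dihydroxy-3,5-bis(3-methylbut-2-en-1-yl)phenyl]-3-(4-hydroxyphenyl)propan-1-one, via mono-prenyl ketone 13 (not isolated)
Conditions: 2-methyl-2-butene (about 40 equiv), second-generation Grubbs catalyst RuCl2(=CHPh)(PCy3)(H2IMes) (5 mol %), CH2Cl2, 40 °C, sealed tube, 16 h
Reagents that add atoms: 2-methyl-2-butene, CC=C(C)C
Why: Double olefin cross-metathesis, in which each terminal allyl alkene exchanges its CH2 end for the isopropylidene of 2-methyl-2-butene (large excess, propene leaves as gas), the ruthenium carbene tolerates free phenols and the ketone, and the trisubstituted prenyl alkenes formed do not react further.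

## Compound list

1 | 1-(2,4-dihydroxyphenyl)ethan-1-one (resacetophenone) | CC(=O)c1ccc(O)cc1O | starting material
2 | allyl bromide | C=CCBr | starting material
3 | 1-[4-(allyloxy)-2-hydroxyphenyl]ethan-1-one | CC(=O)c1ccc(OCC=C)cc1O | intermediate (not isolated)
4 | 1-[2,4-bis(allyloxy)phenyl]ethan-1-one | CC(=O)c1ccc(OCC=C)cc1OCC=C | intermediate
5 | paraformaldehyde (formaldehyde unit) | C=O | starting material
6 | 1-[2,4-bis(allyloxy)phenyl]-3-(diisopropylamino)propan-1-one | CC(C)N(CCC(=O)c1ccc(OCC=C)cc1OCC=C)C(C)C | intermediate (not isolated)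
7 | 1-[2,4-bis(allyloxy)phenyl]prop-2-en-1-one | C=CC(=O)c1ccc(OCC=C)cc1OCC=C | intermediate
8 | 4-hydroxyphenylboronic acid | OB(O)c1ccc(O)cc1 | starting material
9 | 1-[2,4-bis(allyloxy)phenyl]-3-(4-hydroxyphenyl)propan-1-one | O=C(CCc1ccc(O)cc1)c1ccc(OCC=C)cc1OCC=C | intermediate
10 | 1-[3-allyl-4-(allyloxy)-2-hydroxyphenyl]-3-(4-hydroxyphenyl)propan-1-one | O=C(CCc1ccc(O)cc1)c1ccc(OCC=C)c(CC=C)c1O | intermediate (not isolated)
11 | 1-(3,5-diallyl-2,4-dihydroxyphenyl)-3-(4-hydroxyphenyl)propan-1-one | O=C(CCc1ccc(O)cc1)c1cc(CC=C)c(O)c(CC=C)c1O | intermediate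
12 | 2-methyl-2-butene | CC=C(C)C | starting material
13 | 1-[3-allyl-2,4-dihydroxy-5-(3-methylbut-2-en-1-yl)phenyl]-3-(4-hydroxyphenyl)propan-1-one | O=C(CCc1ccc(O)cc1)c1cc(CC=C(C)C)c(O)c(CC=C)c1O | intermediate (not isolated)
14 | Gancaonin J, 1-[2,4-dihydroxy-3,5-bis(3-methylbut-2-en-1-yl)phenyl]-3-(4-hydroxyphenyl)propan-1-one | CC(C)=CCc1cc(C(=O)CCc2ccc(O)cc2)c(O)c(CC=C(C)C)c1O | target

## Summary

Total step count: 5. Longest linear sequence: 5 steps (1 → 4 → 7 → 9 → 11 → 14).

## Steps most likely to fail, and fallbacks

**Step 2 (α-methylenation).** The aryl vinyl ketone 7 may oligomerise on isolation or be contaminated by bis-Mannich products. The fallback sets out from 4 and never isolates 7. A classical Mannich reaction (Me2NH·HCl, (CH2O)n, catalytic HCl, EtOH, reflux, then NaHCO3 work-up) gives the stable amine 1-[2,4-bis(allyloxy)phenyl]-3-(dimethylamino)propan-1-one F1. F1 is fed directly into the rhodium reaction of step 3 (8, [Rh(OH)(cod)]2, K3PO4, dioxane/H2O, 60 °C). Slow loss of dimethylamine releases 7 at low concentration, and it is arylated as it forms. The fallback comes back to the route at 9.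

**Step 3 (rhodium 1,4-addition with an unprotected phenol).** Possible problems are oligomerisation of 7, reversible oxa-Michael addition of the phenol, and protodeboronation of 8. The fallback sets out from 4 and avoids the vinyl ketone altogether by forming the Cα–Cβ bond through enolate alkylation. Deprotonation of the methyl ketone with LiN(SiMe3)2 (1.05 equiv, THF, −78 °C) and C-benzylation with commercial 4-(tert-butyldimethylsilyloxy)benzyl bromide (−78 to 0 °C) gives 1-[2,4-bis(allyloxy)phenyl]-3-[4-(tert-butyldimethylsilyloxy)phenyl]propan-1-one F2. Bu4NF in THF at 0 °C removes the silyl group, and the fallback comes back to the route at 9.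

**Step 4 (double Claisen rearrangement on the full skeleton at 200 °C).** Possible problems are an incomplete second shift, cyclisation of the o-allylphenols, or thermal damage to the diaryl propanone. The fallback sets out from 4 and reverses the order of events.
- The double Claisen rearrangement is run on the simple acetophenone (PhNEt2, 200 °C). It passes through the mono-rearranged phenol 1-[3-allyl-4-(allyloxy)-2-hydroxyphenyl]ethan-1-one F3 (not isolated) to 1-(3,5-diallyl-2,4-dihydroxyphenyl)ethan-1-one F4.
- Triple deprotonation with LiN(SiMe3)2 (3.3 equiv, THF, −78 to 0 °C) and addition of 4-(tert-butyldimethylsilyloxy)benzyl bromide (1.0 equiv) alkylates the methyl carbon, the last-formed and most nucleophilic site. This gives 1-(3,5-diallyl-2,4-dihydroxyphenyl)-3-[4-(tert-butyldimethylsilyloxy)phenyl]propan-1-one F5.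
- Bu4NF in THF then frees the ring B phenol, and the fallback comes back to the route at 11, from which step 5 proceeds as written.

## Further compounds

F1 | step 2 | 1-[2,4-bis(allyloxy)phenyl]-3-(dimethylamino)propan-1-one | CN(C)CCC(=O)c1ccc(OCC=C)cc1OCC=C
F2 | step 3 | 1-[2,4-bis(allyloxy)phenyl]-3-[4-(tert-butyldimethylsilyloxy)phenyl]propan-1-one | CC(C)(C)[Si](C)(C)Oc1ccc(CCC(=O)c2ccc(OCC=C)cc2OCC=C)cc1
F3 | step 4 | 1-[3-allyl-4-(allyloxy)-2-hydroxyphenyl]ethan-1-one (not isolated) | CC(=O)c1ccc(OCC=C)c(CC=C)c1O
F4 | step 4 | 1-(3,5-diallyl-2,4-dihydroxyphenyl)ethan-1-one | CC(=O)c1cc(CC=C)c(O)c(CC=C)c1O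
F5 | step 4 | 1-(3,5-diallyl-2,4-dihydroxyphenyl)-3-[4-(tert-butyldimethylsilyloxy)phenyl]propan-1-one | CC(C)(C)[Si](C)(C)Oc1ccc(CCC(=O)c2cc(CC=C)c(O)c(CC=C)c2O)cc1
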